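## Structural features

The target is a pair of 4-(4-hydroxyphenyl)chroman-2-ones (3,4-dihydrocoumarins) joined through C3–C3′; the two halves differ only in the benzo ring, ring A being a phloroglucinol-type 5,7-diol and ring B carrying hydroxyls on C5′ to C8′. Four stereocentres stand in a row, C4–C3–C3′–C4′, with the configuration 4R,3S,3′S,4′R. In each lactone the hydrogens on C3 and C4 are cis, so the 4-aryl group and the other lactone unit share a face. This is the less stable arrangement, and C3 and C3′ are both α to an aryl ester carbonyl and can epimerise through the enol or enolate. Fragile points are the two aryl lactones (opened by nucleophiles and aqueous base), the eight phenols (the pentaoxygenated ring B is easily oxidised to a quinone), and the doubly benzylic C4 and C4′, which strong acid can ionise from the electron-rich rings. The real difficulty is the control of four contiguous centres across an acyclic bond, two of them contra-thermodynamic, in two halves that are nearly but not quite alike. The key step exploits the oxygenation pattern of ring A: C4a lies between the oxygen-bearing C5 and C8a and can be read as the central carbon of a malonic acid unit, while C6–C7–C8 is an acetone unit flanked by two removable carboxyls. C4, attached to that malonate carbon, is then the β-carbon of a malonate Michael adduct and can be set by amine catalysis before any ring exists.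

## Logic of the disconnections

30 ⇒ 29. The eight phenolic O–H bonds of 30 are traced back to eight O–CH3 bonds. Methyl ethers are the only protection with which ring B is accessible in few steps, and they survive every base, oxidant and carbene of the route. All phenol chemistry is thereby postponed to one operation. That operation must be Lewis-acidic and never basic, because C3 and C3′ of 29 hold the less stable configuration.

29 ⇒ 20 + 28. The bonds C3′–C4′ and O1′–C2′ are cut, which removes the whole ring B lactone. The aldehyde carbon of 20 becomes C2′, its α-carbon becomes C3′, and the exocyclic carbon of 28 becomes C4′. The cut is made there because a carbene-bound enolate adds to such an oxadiene with the catalyst fixing both new centres. Two stereocentres and one ring disappear and the route becomes convergent. The forward step must override the resident centres C3 and C4, must be cis-selective, and must use a base too weak to enolise C3.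

28 ⇒ 27 ⇒ 24 + 25, and 24 ⇒ 21. 28 is too reactive to store and is traced to 27, whose C–S bond is a latent C=C bond. 27 is cut at the bond from the benzylic carbon to ring B and at the C–S bond, giving 24, 25 and a sulfinic acid. 24 has a single free ring position, so regiochemistry is not in question. 24 is traced to 21 by cutting the phenolic C–O bond, since the two ring hydrogens of 21 are equivalent and ortho to a methoxy group. The only demand is that the acid-labile 27 form without a second arylation.

20 ⇒ 18 ⇒ 16 ⇒ 14. The aldehyde of 20 is traced to the terminal alkene of 18, the C3–H bond of 18 to that of its epimer 16, and the C3–allyl bond of 16 to the enolate of 14. An allyl group serves as the C3′–C2′ unit because it gives an intermediate with one acidic hydrogen only. C3 can then be inverted by deprotonation and kinetic protonation before a second lactone with a competing α-hydrogen exists; for that reason the inversion is placed here and not at the end. The forward steps need anti-alkylation and then anti-protonation, both steered by the C4 aryl group, and an alkene cleavage that spares two electron-rich rings.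

14 ⇒ 13 ⇒ 11. The two ring A methyl ethers of 14 are cut back to the hydroxyls of 13, and the hydrogens on C6 and C8 of 13 to the two ester groups of 11, by way of 12. These carboxyls make ring A accessible from carbonyl building blocks and leave by decarboxylation because each is ortho and para to oxygen. Their removal must not touch the lactone or C4, which is why the esters are benzyl.

11 ⇒ 7 + 8. The bonds C5–C6 and C8–C8a of ring A and the lactone bond O1–C2 are cut. Ring A falls into a malonyl unit (C5–C4a–C8a) carried by 7 and an acetone-1,3-dicarboxylate unit (C6–C7–C8) in 8; the lactone oxygen is one of the new ring A hydroxyls. A pentasubstituted benzene ring and a lactone are exchanged for two acyclic pieces, and C4 no longer has to be made by arylating a hindered coumarin. The forward step must acylate at carbon twice, keep the stereocentre next to the malonyl carbon, and leave the third carboxyl of 7 alone until ring A exists. Hence 7 has two acyl chlorides beside one methyl ester, and 8 is used as its magnesium chelate. The (S) descriptor of 7 and the (R) descriptor of C4 in 11 denote the same spatial arrangement; only the ranking changes once ring A outranks the anisyl group.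

7 ⇒ 6 ⇒ 5 ⇒ 4 ⇒ 3. Only functional groups change: acyl chlorides to the diacid 6, its carboxyls to the benzyl esters of 5, the methyl ester of 5 to the acid 4, and this to the aldehyde 3. The purpose is to tell three carboxyl carbons apart. The two that enter ring A are masked as benzyl esters removable by hydrogen, and the one that becomes C2 as a methyl ester. None of these steps may be basic enough for retro-Michael cleavage.

3 ⇒ 1 + 2. The bond between the stereocentre and the malonate carbon (the later C4–C4a bond) is cut. This is the retron of an amine-catalysed conjugate addition, which sets C4 with high and predictable selectivity from two simple achiral compounds. The forward step must deliver 2 to one face of the iminium ion of 1 and must not be reversed later.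

## Other disconnections considered

Alternative 1: The cut is made at the two C4–aryl bonds, with C3–H and C3′–H formed in the same event. This leads to the planar, achiral 3,3′-bicoumarin A2 and two equivalents of 4-methoxyphenylboronic acid A3. In the forward key step Rh(acac)(C2H4)2 with a chiral SEGPHOS-type bisphosphine would add the aryl group to both C3=C4 bonds (Hayashi–Miyaura conjugate arylation), and the two rhodium enolates would be protonated to give A1, which is identical with 29. A1 carries eight methyl ethers (two on ring A, four on ring B, one on each 4-aryl group); it is the octa-O-methyl ether of the target, which has no ninth hydroxyl.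
- In its favour: no ring closes, no protecting group changes, both C4 centres come from one catalyst, and A2 should be accessible in few steps. On step economy and convergence this alternative is clearly the better one. Applied to the flat coumarin analogue of 14, the same catalysis would even reach 14 in a single step.
- Against it here: the arylation is well behaved for coumarins unsubstituted at C3, whereas each acceptor in A2 is a trisubstituted, cross-conjugated enoate whose C4 is screened by a peri methoxy group. After the first addition the rhodium enolate is conjugated with the second coumarin, so isomerisation and 1,6-pathways compete with protonation. The electron-rich A3 is also prone to protodeboronation in the aqueous basic medium.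
- Decisive point: C3 and C3′ would be formed by protonation that the catalyst does not govern, in a hot basic medium that equilibrates towards the trans lactones, whereas the target needs cis twice.
- Comparison: the chosen plan is longer, but it names a controlling element for every centre (amine catalyst for C4, C4 for C3, carbene catalyst for C3′ and C4′) and avoids conjugate addition to a hindered position altogether.

Alternative 2: C3–C3′ is cut together with a temporary C4–C4′ bond, so that the four central carbons become a cyclobutane made from two molecules of the cinnamoyl imidazole A4. In the forward key step visible light, the triplet sensitiser Ir(ppy)3 and a chiral phosphoric acid would dimerise A4 head to head to the all-trans cyclobutane A5 (δ-truxinate type). The strained bond between the two aryl-bearing carbons would later be opened oxidatively and each benzylic carbon arylated by a phenol.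
- In its favour: the C3–C3′ bond and both of its stereocentres come from an achiral monomer in one catalytic enantioselective step, and the (1S,2S) configuration of the acyl-bearing carbons of A5 maps correctly onto 3S,3′S. In this respect, and in step count, the alternative is better than the chosen plan.
- Against it here: the two benzylic carbons of A5 are equivalent, yet one must receive a phloroglucinol-type ring and the other a tetraoxygenated one, so a one-pot opening would be statistical. C4 and C4′ would be re-made at cationic or quinone-methide-like carbons with nothing to fix their configuration, although they must end cis to C3 and C3′. Radical-cation opening of an electron-rich cyclobutane can also revert to two molecules of A4, and the acyl imidazoles must still be exchanged for aryl lactones.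
- Comparison: the alternative is stronger on C3/C3′ and weaker on C4/C4′, which the chosen plan fixes first and most reliably. The chosen plan has no step that must tell two identical ends of one molecule apart.

Alternative 3: The cut is made at C4–C4a, C4′–C4a′ and both lactone C–O bonds. Rings A and B are removed as the free phenols phloroglucinol A8 and 24, leaving the bicyclic dilactone A7, the 8–8′ dehydrodimer of p-coumaric acid A9. In the forward key step BF3·OEt2 would open A7 at each benzylic C–O bond, first with A8 and then with 24, and each liberated acid would close on the neighbouring phenol to give A6, the 5′,6′,7′,8′-tetra-O-methyl ether of the target.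
- In its favour: it follows the likely biogenesis, needs two or three steps from A9, leaves ring A and both 4-hydroxyphenyl groups unprotected, and has only four methyl ethers to remove. C3–C3′ comes preformed in the cis-fused A7, whose (3R,3aR,6R,6aR) enantiomer corresponds to 3S,3′S. In step and protecting-group economy it is far better than the chosen plan, and it is its equal in ending with a boron-halide demethylation.
- Against it here: oxidative dimerisation of A9 would give racemic A7, so the single enantiomer needs a resolution or an enantioselective phenol coupling that cannot be taken for granted. The two benzylic positions of A7 are equivalent, so two different phenols would give homo-adducts beside the mixed product. C4 and C4′ would form through p-quinone-methide-like cations under substrate control, where attack anti to the C3 substituent and acid-promoted re-ionisation both lead towards trans lactones.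
- Comparison: the chosen plan is longer and spends steps on protection, but it controls absolute configuration from the first step and does not rely on an equilibrium under Lewis acid to set C4 and C4′.

Key step: step 6

Assumption: the antipode of the chiral catalyst in step 1 is assigned from the usual face-shielding model of iminium ions; should the model fail here, the other antipode is used and the route is otherwise unchanged. For step 14, the enantiomer of the carbene catalyst that gives 29 is fixed in a first screen.

## Route

Step 1
Reactants: 1 4-methoxycinnamaldehyde; 2 dibenzyl malonate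
Product: 3 dibenzyl 2-[(1S)-1-(4-methoxyphenyl)-3-oxopropyl]propanedioate
Conditions: (R)-2-{bis[3,5-bis(trifluoromethyl)phenyl][(trimethylsilyl)oxy]methyl}pyrrolidine (10 mol %), PhCO2H (10 mol %), EtOH, 0 °C → rt
Reagents that add atoms: none
Why: Iminium-ion Michael addition; the bulky arm of the amine screens one face of the s-trans iminium ion of 1 and 2 adds to the open (Re) face of the β-carbon, which sets the future C4 as (S) in 3 (it becomes 4R once ring A outranks the anisyl group). This is the established organocatalytic malonate–enal addition, and the electron-rich aryl group should only slow it.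

Step 2
Reactants: 3 dibenzyl 2-[(1S)-1-(4-methoxyphenyl)-3-oxopropyl]propanedioate
Product: 4 (3S)-5-(benzyloxy)-4-[(benzyloxy)carbonyl]-3-(4-methoxyphenyl)-5-oxopentanoic acid
Conditions: NaClO2, NaH2PO4, 2-methyl-2-butene, t-BuOH/H2O, 0 °C → rt
Reagents that add atoms: sodium chlorite, [Na+].[O-]Cl=O
Why: Pinnick oxidation under buffered, non-basic conditions, so that neither retro-Michael loss of the malonate nor benzyl ester cleavage should intervene; the alkene removes HOCl before it can chlorinate the anisyl ring or the malonate C–H.

Step 3
Reactants: 4 (3S)-5-(benzyloxy)-4-[(benzyloxy)carbonyl]-3-(4-methoxyphenyl)-5-oxopentanoic acid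
Product: 5 dibenzyl 2-[(1S)-3-methoxy-1-(4-methoxyphenyl)-3-oxopropyl]propanedioate
Conditions: Me3SiCHN2, MeOH/toluene (1:4), 0 °C → rt
Reagents that add atoms: (trimethylsilyl)diazomethane, C[Si](C)(C)C=[N+]=[N-]
Why: Esterification with a diazoalkane, in which the acid protonates the reagent and methanol releases the methylating species; the neutral conditions leave the malonate and the stereocentre untouched. The methyl ester marks the carboxyl that becomes C2 and keeps it unreactive when the other two are activated.

Step 4
Reactants: 5 dibenzyl 2-[(1S)-3-methoxy-1-(4-methoxyphenyl)-3-oxopropyl]propanedioate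
Product: 6 2-[(1S)-3-methoxy-1-(4-methoxyphenyl)-3-oxopropyl]propanedioic acid
Conditions: H2 (1 atm), 10 % Pd/C, EtOAc, rt
Reagents that add atoms: none
Why: Hydrogenolysis of both benzyl esters gives the malonic acid under neutral conditions at room temperature, below the temperature of decarboxylation; the methyl ester and the aryl methyl ether are inert.

Step 5
Reactants: 6 2-[(1S)-3-methoxy-1-(4-methoxyphenyl)-3-oxopropyl]propanedioic acid
Product: 7 2-[(1S)-3-methoxy-1-(4-methoxyphenyl)-3-oxopropyl]propanedioyl dichloride
Conditions: (COCl)2, DMF (cat.), CH2Cl2, 0 °C → rt; evaporate, use at once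
Reagents that add atoms: oxalyl chloride, ClC(=O)C(Cl)=O
Why: Acid chloride formation through the chloroiminium salt of DMF, the standard route to monosubstituted malonyl dichlorides; the crude product is used immediately because loss of HCl to the chlorocarbonyl ketene is its main decay path.

Step 6
Reactants: 7 2-[(1S)-3-methoxy-1-(4-methoxyphenyl)-3-oxopropyl]propanedioyl dichloride; 8 dibenzyl 3-oxopentanedioate (dibenzyl 1,3-acetonedicarboxylate)
Product: 11 dibenzyl (4R)-5,7-dihydroxy-4-(4-methoxyphenyl)-2-oxochromane-6,8-dicarboxylate, via C-acylated acyl chloride 9 (not isolated), via phloroglucinol triester 10 (not isolated)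
Conditions: 8, MgCl2 (2.2 equiv), Et3N (4.5 equiv), MeCN, 0 °C; 7 in CH2Cl2 (slow addition), 0 → 40 °C; 1 M HCl; then TsOH·H2O (cat.), toluene, 80 °C
Reagents that add atoms: none
Why: One acyl chloride of 7 (directly or through the chlorocarbonyl ketene formed by loss of HCl) acylates the magnesium-chelated enolate of 8 at carbon to give 9, a Claisen-type C-acylation under soft enolisation. The remaining methylene carbon of the same chelate then attacks the second acyl chloride in a Dieckmann-type 6-exo-trig closure (bonds C5–C6 and C8–C8a), giving ring A as a cyclohexane-1,3,5-trione that tautomerises to phloroglucinol 10 without loss of any atom. Any enol lactone (4-hydroxy-2-pyranone) from competing O-acylation is an activated ester and should be reopened by the same carbanion under Et3N/MgCl2, so both paths converge on 10. The closest known reaction type is the double C-acylation of acetonedicarboxylate and related 1,3-dicarbonyl bis-nucleophiles by malonyl dichlorides to phloroglucinol dicarboxylates. On acidification and warming with TsOH one of the two equivalent hydroxyls flanking C4a closes the lactone on the methyl ester (6-exo-trig acyl substitution, bond O1–C2), helped by loss of methanol and by the crowding around C4. No stereocentre is formed; C4 is the centre from step 1, it carries no acidic hydrogen, and retro-Michael loss of the malonyl unit would need an ester enolate at C3 that this base cannot form. The step needs C- over O-acylation, secured by magnesium chelation of both enolate oxygens, and ring closure over chain growth, secured by slow addition of 7 since the second acylation is intramolecular. Benzyl esters are chosen in 8 because the hydrogen-bonded 2,6-dioxygenated benzoate esters of ring A resist saponification, whereas benzyl groups leave by hydrogenolysis without touching the lactone.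

Step 7
Reactants: 11 dibenzyl (4R)-5,7-dihydroxy-4-(4-methoxyphenyl)-2-oxochromane-6,8-dicarboxylate
Product: 13 (4R)-5,7-dihydroxy-4-(4-methoxyphenyl)chroman-2-one, via diacid 12 (not isolated)
Conditions: H2 (1 atm), 10 % Pd/C, THF/EtOAc, rt; filter; then dioxane/H2O (10:1), 90 °C
Reagents that add atoms: none
Why: Hydrogenolysis frees the two ring A carboxylic acids, and 2,4,6-trioxygenated benzoic acids lose CO2 on mild heating by ipso-protonation (protodecarboxylation); no base touches the lactone or C4.

Step 8
Reactants: 13 (4R)-5,7-dihydroxy-4-(4-methoxyphenyl)chroman-2-one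
Product: 14 (4R)-5,7-dimethoxy-4-(4-methoxyphenyl)chroman-2-one
Conditions: Me2SO4, K2CO3, anhydrous acetone, rt → 40 °C
Reagents that add atoms: dimethyl sulfate, COS(=O)(=O)OC
Why: Williamson O-methylation of the two acidic phloroglucinol-type hydroxyls with a hard electrophile, which favours O- over C-alkylation; dry carbonate in acetone is too weak and too insoluble to open the lactone or enolise C3.

Step 9
Reactants: 14 (4R)-5,7-dimethoxy-4-(4-methoxyphenyl)chroman-2-one
Product: 16 (3S,4R)-3-allyl-5,7-dimethoxy-4-(4-methoxyphenyl)chroman-2-one (3,4-trans), via lithium enolate 15 (not isolated)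
Conditions: LiN(SiMe3)2 (1.05 equiv), THF, −78 °C; allyl bromide, −78 → −40 °C
Reagents that add atoms: allyl bromide, C=CCBr
Why: Lactone enolate alkylation; enolate 15 is planar at C3 and the C4 aryl group, held pseudo-axial by the peri 5-methoxy group, covers one face, so the halide should enter anti to it and give the 3,4-trans lactone (3S). The allyl group is the masked C3′–C2′ unit.

Step 10
Reactants: 16 (3S,4R)-3-allyl-5,7-dimethoxy-4-(4-methoxyphenyl)chroman-2-one
Product: 18 (3R,4R)-3-allyl-5,7-dimethoxy-4-(4-methoxyphenyl)chroman-2-one (3,4-cis), via lithium enolate 17 (not isolated)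
Conditions: LiN(i-Pr)2 (1.1 equiv), THF, −78 °C; then 2,6-di-tert-butyl-4-methylphenol in THF, −78 °C; aq. NH4Cl
Reagents that add atoms: none
Why: Deprotonation and kinetic protonation; 16 has a single acidic hydrogen, and enolate 17 should be protonated by the bulky phenol from the face anti to the pseudo-axial C4 aryl group, which puts the new hydrogen trans and the allyl group cis to the aryl group (3R), the less stable epimer the target needs. Irreversible proton transfer at −78 °C prevents equilibration.

Step 11
Reactants: 18 (3R,4R)-3-allyl-5,7-dimethoxy-4-(4-methoxyphenyl)chroman-2-one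
Product: 20 2-[(3R,4R)-5,7-dimethoxy-4-(4-methoxyphenyl)-2-oxochroman-3-yl]acetaldehyde, via diol 19 (not isolated)
Conditions: OsO4 (2 mol %), NaIO4 (4 equiv), 2,6-lutidine, dioxane/H2O (3:1), rt
Reagents that add atoms: osmium tetroxide, O=[Os](=O)(=O)=O (oxygen carrier, regenerated by periodate); sodium periodate, [Na+].[O-]I(=O)(=O)=O
Why: Lemieux–Johnson oxidation; osmylation to diol 19 and periodate cleavage in the same flask give the aldehyde. The buffered medium is not basic enough to epimerise C3 and, unlike ozone, does not attack the two electron-rich aryl rings.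

Step 12
Reactants: 21 1,2,3,4-tetramethoxybenzene
Product: 24 2,3,4,5-tetramethoxyphenol, via aryllithium 22 (not isolated), via boronate 23 (not isolated)
Conditions: n-BuLi, TMEDA, THF, 0 °C → rt; B(OMe)3, −78 °C → rt; then H2O2 (30 % aq.), AcOH, 0 °C
Reagents that add atoms: hydrogen peroxide, OO; trimethyl borate, COB(OC)OC (boron of 23 only)
Why: Directed ortho-lithiation (both ring hydrogens of 21 are equivalent and ortho to a methoxy group), borylation and oxidative aryl shift from boron to oxygen give the phenol in one flask; acidic peroxide avoids air oxidation of the electron-rich phenolate.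

Step 13
Reactants: 24 2,3,4,5-tetramethoxyphenol; 25 4-methoxybenzaldehyde
Product: 27 racemic 2,3,4,5-tetramethoxy-6-[(4-methoxyphenyl)(4-methylbenzenesulfonyl)methyl]phenol, via benzhydrol 26 (not isolated)
Conditions: p-TolSO2H (1.2 equiv), TsOH·H2O (5 mol %), CH2Cl2, rt
Reagents that add atoms: 4-methylbenzenesulfinic acid, Cc1ccc(S(=O)O)cc1
Why: Acid-promoted three-component reaction; Friedel–Crafts hydroxyalkylation of 24 at its only free position (ortho to OH, para to a methoxy group) gives benzhydrol 26, which ionises to a doubly stabilised benzylic cation that the sulfinate captures at sulfur. The sulfone is a storable source of the quinone methide, and its stereocentre is lost in step 14.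

Step 14
Reactants: 20 2-[(3R,4R)-5,7-dimethoxy-4-(4-methoxyphenyl)-2-oxochroman-3-yl]acetaldehyde; 27 racemic 2,3,4,5-tetramethoxy-6-[(4-methoxyphenyl)(4-methylbenzenesulfonyl)methyl]phenol
Product: 29 (3S,3′S,4R,4′R)-5,5′,6′,7,7′,8′-hexamethoxy-4,4′-bis(4-methoxyphenyl)-[3,3′-bichromane]-2,2′-dione, via quinone methide 28 (not isolated)
Conditions: 27, K2CO3 (2.5 equiv), 4 Å MS, CH2Cl2, rt, 30 min; then 20, cis-2-mesityl-5a,10b-dihydro-4H,6H-indeno[2,1-b][1,2,4]triazolo[4,3-d][1,4]oxazin-2-ium chloride (15 mol %, as whichever enantiomer delivers the 3′S,4′R configuration), 3,3′,5,5′-tetra-tert-butyl-4,4′-diphenoquinone (1.2 equiv), 0 °C → rt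
Reagents that add atoms: none
Why: Carbene-catalysed oxidative [4+2] annulation; the carbene adds to 20, the adduct is oxidised by the diphenoquinone to an acyl azolium and deprotonated to the (Z)-azolium enolate, which adds to quinone methide 28 (released from 27 by carbonate) in an endo hetero-Diels–Alder sense, and acyl transfer to the phenolate closes the ring B lactone and frees the carbene. The aminoindanol wall of the catalyst fixes the enolate face (C3′, S) and the endo approach places the 4′-aryl group cis to C3 (C4′, R). The weak heterogeneous base should leave the cis centre C3 untouched; its descriptor changes from R to S only because C3′ now outranks C4.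

Step 15
Reactants: 29 (3S,3′S,4R,4′R)-5,5′,6′,7,7′,8′-hexamethoxy-4,4′-bis(4-methoxyphenyl)-[3,3′-bichromane]-2,2′-dione
Product: 30 (3S,3′S,4R,4′R)-5,5′,6′,7,7′,8′-hexahydroxy-4,4′-bis(4-hydroxyphenyl)-[3,3′-bichromane]-2,2′-dione (CNP0064734.1)
Conditions: BBr3 (16 equiv), CH2Cl2, −78 → 0 °C; MeOH, then degassed H2O (ascorbic acid), argon
Reagents that add atoms: none
Why: Lewis-acid cleavage of all eight aryl methyl ethers by bromide attack on the methyl groups of the ether–borane adducts. The conditions are non-basic, so C3 and C3′ should not be enolised, and an opened aryl lactone recloses on aqueous work-up (either ortho oxygen gives the same lactone in both rings); degassed work-up protects ring B from air.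

## Compound list

1 | (E)-3-(4-methoxyphenyl)prop-2-enal (4-methoxycinnamaldehyde) | COc1ccc(/C=C/C=O)cc1 | starting material
2 | dibenzyl malonate | O=C(CC(=O)OCc1ccccc1)OCc1ccccc1 | starting material
3 | dibenzyl 2-[(1S)-1-(4-methoxyphenyl)-3-oxopropyl]propanedioate | O=CC[C@H](c1ccc(OC)cc1)C(C(=O)OCc1ccccc1)C(=O)OCc1ccccc1 | intermediate
4 | (3S)-5-(benzyloxy)-4-[(benzyloxy)carbonyl]-3-(4-methoxyphenyl)-5-oxopentanoic acid | OC(=O)C[C@H](c1ccc(OC)cc1)C(C(=O)OCc1ccccc1)C(=O)OCc1ccccc1 | intermediate
5 | dibenzyl 2-[(1S)-3-methoxy-1-(4-methoxyphenyl)-3-oxopropyl]propanedioate | COC(=O)C[C@H](c1ccc(OC)cc1)C(C(=O)OCc1ccccc1)C(=O)OCc1ccccc1 | intermediate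
6 | 2-[(1S)-3-methoxy-1-(4-methoxyphenyl)-3-oxopropyl]propanedioic acid | COC(=O)C[C@H](c1ccc(OC)cc1)C(C(=O)O)C(=O)O | intermediate
7 | 2-[(1S)-3-methoxy-1-(4-methoxyphenyl)-3-oxopropyl]propanedioyl dichloride | COC(=O)C[C@H](c1ccc(OC)cc1)C(C(=O)Cl)C(=O)Cl | intermediate
8 | dibenzyl 3-oxopentanedioate (dibenzyl 1,3-acetonedicarboxylate) | O=C(CC(=O)OCc1ccccc1)CC(=O)OCc1ccccc1 | starting material
9 | dibenzyl 2-[(3S)-2-(chlorocarbonyl)-5-methoxy-3-(4-methoxyphenyl)-5-oxopentanoyl]-3-oxopentanedioate (enolisable centres undefined) | COC(=O)C[C@H](c1ccc(OC)cc1)C(C(=O)Cl)C(=O)C(C(=O)OCc1ccccc1)C(=O)CC(=O)OCc1ccccc1 | intermediate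
10 | dibenzyl 2,4,6-trihydroxy-5-[(1R)-3-methoxy-1-(4-methoxyphenyl)-3-oxopropyl]benzene-1,3-dicarboxylate | COC(=O)C[C@H](c1ccc(OC)cc1)c1c(O)c(C(=O)OCc2ccccc2)c(O)c(C(=O)OCc2ccccc2)c1O | intermediate
11 | dibenzyl (4R)-5,7-dihydroxy-4-(4-methoxyphenyl)-2-oxochromane-6,8-dicarboxylate | O=C1C[C@H](c2ccc(OC)cc2)c2c(O)c(C(=O)OCc3ccccc3)c(O)c(C(=O)OCc3ccccc3)c2O1 | intermediate
12 | (4R)-5,7-dihydroxy-4-(4-methoxyphenyl)-2-oxochromane-6,8-dicarboxylic acid | O=C1C[C@H](c2ccc(OC)cc2)c2c(O)c(C(=O)O)c(O)c(C(=O)O)c2O1 | intermediate
13 | (4R)-5,7-dihydroxy-4-(4-methoxyphenyl)chroman-2-one | O=C1C[C@H](c2ccc(OC)cc2)c2c(O)cc(O)cc2O1 | intermediate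
14 | (4R)-5,7-dimethoxy-4-(4-methoxyphenyl)chroman-2-one | O=C1C[C@H](c2ccc(OC)cc2)c2c(OC)cc(OC)cc2O1 | intermediate
15 | lithium (4R)-5,7-dimethoxy-4-(4-methoxyphenyl)-4H-chromen-2-olate | [Li]OC1=C[C@H](c2ccc(OC)cc2)c2c(OC)cc(OC)cc2O1 | intermediate
16 | (3S,4R)-3-allyl-5,7-dimethoxy-4-(4-methoxyphenyl)chroman-2-one (3,4-trans) | O=C1Oc2cc(OC)cc(OC)c2[C@@H](c2ccc(OC)cc2)[C@@H]1CC=C | intermediate
17 | lithium (4R)-3-allyl-5,7-dimethoxy-4-(4-methoxyphenyl)-4H-chromen-2-olate | [Li]OC1=C(CC=C)[C@H](c2ccc(OC)cc2)c2c(OC)cc(OC)cc2O1 | intermediate
18 | (3R,4R)-3-allyl-5,7-dimethoxy-4-(4-methoxyphenyl)chroman-2-one (3,4-cis) | O=C1Oc2cc(OC)cc(OC)c2[C@@H](c2ccc(OC)cc2)[C@H]1CC=C | intermediate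
19 | (3R,4R)-3-(2,3-dihydroxypropyl)-5,7-dimethoxy-4-(4-methoxyphenyl)chroman-2-one (both carbinol epimers) | O=C1Oc2cc(OC)cc(OC)c2[C@@H](c2ccc(OC)cc2)[C@H]1CC(O)CO | intermediate
20 | 2-[(3R,4R)-5,7-dimethoxy-4-(4-methoxyphenyl)-2-oxochroman-3-yl]acetaldehyde (3,4-cis) | O=C1Oc2cc(OC)cc(OC)c2[C@@H](c2ccc(OC)cc2)[C@H]1CC=O | intermediate
21 | 1,2,3,4-tetramethoxybenzene | COc1ccc(OC)c(OC)c1OC | starting material
22 | (2,3,4,5-tetramethoxyphenyl)lithium | [Li]c1cc(OC)c(OC)c(OC)c1OC | intermediate
23 | dimethyl (2,3,4,5-tetramethoxyphenyl)boronate | COB(OC)c1cc(OC)c(OC)c(OC)c1OC | intermediate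
24 | 2,3,4,5-tetramethoxyphenol | COc1cc(O)c(OC)c(OC)c1OC | intermediate
25 | 4-methoxybenzaldehyde | COc1ccc(C=O)cc1 | starting material
26 | racemic 2-[hydroxy(4-methoxyphenyl)methyl]-3,4,5,6-tetramethoxyphenol | COc1ccc(C(O)c2c(O)c(OC)c(OC)c(OC)c2OC)cc1 | intermediate
27 | racemic 2,3,4,5-tetramethoxy-6-[(4-methoxyphenyl)(4-methylbenzenesulfonyl)methyl]phenol | COc1ccc(C(c2c(O)c(OC)c(OC)c(OC)c2OC)S(=O)(=O)c2ccc(C)cc2)cc1 | intermediate
28 | 2,3,4,5-tetramethoxy-6-[(4-methoxyphenyl)methylidene]cyclohexa-2,4-dien-1-one (alkene geometry not fixed) | COc1ccc(C=C2C(=O)C(OC)=C(OC)C(OC)=C2OC)cc1 | intermediate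
29 | (3S,3′S,4R,4′R)-5,5′,6′,7,7′,8′-hexamethoxy-4,4′-bis(4-methoxyphenyl)-[3,3′-bichromane]-2,2′-dione | O=C1Oc2cc(OC)cc(OC)c2[C@@H](c2ccc(OC)cc2)[C@H]1[C@H]1C(=O)Oc2c(OC)c(OC)c(OC)c(OC)c2[C@H]1c1ccc(OC)cc1 | intermediate
30 | (3S,3′S,4R,4′R)-5,5′,6′,7,7′,8′-hexahydroxy-4,4′-bis(4-hydroxyphenyl)-[3,3′-bichromane]-2,2′-dione (CNP0064734.1) | O=C1Oc2cc(O)cc(O)c2[C@@H](c2ccc(O)cc2)[C@H]1[C@H]1C(=O)Oc2c(O)c(O)c(O)c(O)c2[C@H]1c1ccc(O)cc1 | target

## Step count and risks

Total step count: 15. Longest linear sequence: 13 (steps 1–11, 14 and 15); steps 12 and 13 form the ring B branch.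

Step 6 (key step). The most likely failure is diversion of 9 into O-acylation. The enol oxygen of the tricarbonyl chelate, or a second molecule of 8, may capture the second acyl chloride (or the chlorocarbonyl ketene) faster than the remaining methylene carbon does, and ketene self-condensation would add oligomers. The fallback sets out from 7 and 8 and makes the O-acylation the planned event. Without magnesium (Et3N, CH2Cl2, −20 °C to room temperature) 7 and 8 should give the enol lactone benzyl 6-[2-(benzyloxy)-2-oxoethyl]-4-hydroxy-3-[(1R)-3-methoxy-1-(4-methoxyphenyl)-3-oxopropyl]-2-oxo-2H-pyran-5-carboxylate F1, the usual outcome of monosubstituted malonyl dichlorides with β-keto esters, which is isolated. A non-nucleophilic base (LiN(SiMe3)2, THF, −78 to 0 °C) then deprotonates the side-chain methylene on C6 of the pyranone. The carbanion attacks the lactone carbonyl, the ring oxygen leaves as an enolate, and the carbocycle tautomerises to 10 (pyranone-to-phloroglucinol rearrangement, an intramolecular Claisen condensation on an enol ester). Acid-catalysed lactonisation as in step 6 brings the route back at 11.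

Step 14. Two things are most likely to go wrong. Turnover may be sluggish, because the azolium enolate from 20 is β-branched and the electrophilic carbon of 28 is flanked by a methoxy group, so that acyl transfer to the phenol of 27 or over-oxidation to the acid can win. Selectivity may erode, because that same methoxy group disfavours the endo arrangement and the resident centres of 20 may oppose the catalyst. The fallback sets out from 20 and 27, sets C4′ by enamine instead of carbene catalysis, and sets C3 and C3′ afterwards. A diarylprolinol silyl ether (the antipode that attacks the required face of 28) with K2CO3 in CH2Cl2 should join the enamine of 20 to 28 and close the hemiacetal (3S,4R)-3-[(3R,4R)-2-hydroxy-5,6,7,8-tetramethoxy-4-(4-methoxyphenyl)chroman-3-yl]-5,7-dimethoxy-4-(4-methoxyphenyl)chroman-2-one F2. Oxidation with PhI(OAc)2 and catalytic TEMPO would give the bis-lactone (3S,3′R,4R,4′R)-5,5′,6′,7,7′,8′-hexamethoxy-4,4′-bis(4-methoxyphenyl)-[3,3′-bichromane]-2,2′-dione F3, the 3′-epimer of 29; the configuration of C3 and C3′ at this point is immaterial. F3 is converted into its bis-enolate (LiN(i-Pr)2, 2.2 equiv, THF, −78 °C) and quenched with 2,6-di-tert-butyl-4-methylphenol. Each enolate carbon should be protonated anti to its own neighbouring aryl group, as in step 10, which sets C3 and C3′ cis and brings the route back at 29.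

Step 10. The risk is poor facial discrimination in the proton transfer: a proton is a small electrophile, and internal return from diisopropylamine or equilibration on warming would give back the trans compound 16. Fragmentation of the aryl ester enolate 17 to ketene and phenolate is a second risk if the temperature rises. The fallback sets out from 14, comes back at 20, and delivers the C3 hydrogen by catalytic hydrogenation instead of protonation. Aldol addition of enolate 15 to 2,2-dimethoxyacetaldehyde should give (3R,4R)-3-(1-hydroxy-2,2-dimethoxyethyl)-5,7-dimethoxy-4-(4-methoxyphenyl)chroman-2-one F4. Dehydration under neutral conditions (methyl N-(triethylammoniosulfonyl)carbamate, toluene, 50 °C), chosen so that the double bond does not move into the ring, should give (3E,4R)-3-(2,2-dimethoxyethylidene)-5,7-dimethoxy-4-(4-methoxyphenyl)chroman-2-one F5. Hydrogenation (H2, Pd/C, EtOAc) adds hydrogen to the face of the exocyclic alkene anti to the C4 aryl group and should give the cis acetal (3R,4R)-3-(2,2-dimethoxyethyl)-5,7-dimethoxy-4-(4-methoxyphenyl)chroman-2-one F6. Mild aqueous acid (HCO2H–H2O, room temperature) then frees 20; this sequence replaces steps 9 to 11.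

Step 15. Eight ether cleavages must all go to completion, four of them on adjacent carbons of ring B. The likely failures are partial demethylation, slow acid-promoted epimerisation at C3 and C3′ if the mixture stands long with HBr, and air oxidation of the pentaoxygenated ring during isolation. The fallback goes from 29 to 30 by capture and release. The crude polyphenol is not isolated but acetylated at once (Ac2O, pyridine, 0 °C, brief) to (3S,3′S,4R,4′R)-4,4′-bis(4-acetoxyphenyl)-2,2′-dioxo-[3,3′-bichromane]-5,5′,6′,7,7′,8′-hexayl hexaacetate F7, which should be air-stable and chromatographable, so that under-cleaved material can be separated and recycled. The acetates are then removed by neutral transesterification (NH4OAc, degassed aqueous MeOH, room temperature), which gives 30.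

## Further compounds

F1 | step 6 | benzyl 6-[2-(benzyloxy)-2-oxoethyl]-4-hydroxy-3-[(1R)-3-methoxy-1-(4-methoxyphenyl)-3-oxopropyl]-2-oxo-2H-pyran-5-carboxylate | O=C1OC(CC(=O)OCc2ccccc2)=C(C(=O)OCc2ccccc2)C(O)=C1[C@H](CC(=O)OC)c1ccc(OC)cc1
F2 | step 14 | (3S,4R)-3-[(3R,4R)-2-hydroxy-5,6,7,8-tetramethoxy-4-(4-methoxyphenyl)chroman-3-yl]-5,7-dimethoxy-4-(4-methoxyphenyl)chroman-2-one (both anomers) | O=C1Oc2cc(OC)cc(OC)c2[C@@H](c2ccc(OC)cc2)[C@H]1[C@@H]1C(O)Oc2c(OC)c(OC)c(OC)c(OC)c2[C@H]1c1ccc(OC)cc1
F3 | step 14 | (3S,3′R,4R,4′R)-5,5′,6′,7,7′,8′-hexamethoxy-4,4′-bis(4-methoxyphenyl)-[3,3′-bichromane]-2,2′-dione | O=C1Oc2cc(OC)cc(OC)c2[C@@H](c2ccc(OC)cc2)[C@H]1[C@@H]1C(=O)Oc2c(OC)c(OC)c(OC)c(OC)c2[C@H]1c1ccc(OC)cc1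
F4 | step 10 | (3R,4R)-3-(1-hydroxy-2,2-dimethoxyethyl)-5,7-dimethoxy-4-(4-methoxyphenyl)chroman-2-one (both carbinol epimers) | O=C1Oc2cc(OC)cc(OC)c2[C@@H](c2ccc(OC)cc2)[C@@H]1C(O)C(OC)OC
F5 | step 10 | (3E,4R)-3-(2,2-dimethoxyethylidene)-5,7-dimethoxy-4-(4-methoxyphenyl)chroman-2-one | O=C1Oc2cc(OC)cc(OC)c2[C@@H](c2ccc(OC)cc2)/C1=C\C(OC)OC
F6 | step 10 | (3R,4R)-3-(2,2-dimethoxyethyl)-5,7-dimethoxy-4-(4-methoxyphenyl)chroman-2-one | O=C1Oc2cc(OC)cc(OC)c2[C@@H](c2ccc(OC)cc2)[C@H]1CC(OC)OC
F7 | step 15 | (3S,3′S,4R,4′R)-4,4′-bis(4-acetoxyphenyl)-2,2′-dioxo-[3,3′-bichromane]-5,5′,6′,7,7′,8′-hexayl hexaacetate | O=C1Oc2cc(OC(C)=O)cc(OC(C)=O)c2[C@@H](c2ccc(OC(C)=O)cc2)[C@H]1[C@H]1C(=O)Oc2c(OC(C)=O)c(OC(C)=O)c(OC(C)=O)c(OC(C)=O)c2[C@H]1c1ccc(OC(C)=O)cc1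
A1 | alternative 1 | (3S,3′S,4R,4′R)-5,5′,6′,7,7′,8′-hexamethoxy-4,4′-bis(4-methoxyphenyl)-[3,3′-bichromane]-2,2′-dione (octa-O-methyl ether of the target, identical with 29) | O=C1Oc2cc(OC)cc(OC)c2[C@@H](c2ccc(OC)cc2)[C@H]1[C@H]1C(=O)Oc2c(OC)c(OC)c(OC)c(OC)c2[C@H]1c1ccc(OC)cc1
A2 | alternative 1 | 5,5′,6′,7,7′,8′-hexamethoxy-2H,2′H-[3,3′-bichromene]-2,2′-dione | O=C1Oc2cc(OC)cc(OC)c2C=C1C1=Cc2c(OC)c(OC)c(OC)c(OC)c2OC1=O
A3 | alternative 1 | 4-methoxyphenylboronic acid | COc1ccc(B(O)O)cc1
A4 | alternative 2 | (E)-3-(4-methoxyphenyl)-1-(1-methyl-1H-imidazol-2-yl)prop-2-en-1-one | COc1ccc(/C=C/C(=O)c2nccn2C)cc1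
A5 | alternative 2 | [(1S,2S,3R,4R)-3,4-bis(4-methoxyphenyl)cyclobutane-1,2-diyl]bis[(1-methyl-1H-imidazol-2-yl)methanone] | O=C(c1nccn1C)[C@H]1[C@H](c2ccc(OC)cc2)[C@@H](c2ccc(OC)cc2)[C@@H]1C(=O)c1nccn1C
A6 | alternative 3 | (3S,3′S,4R,4′R)-5,7-dihydroxy-4,4′-bis(4-hydroxyphenyl)-5′,6′,7′,8′-tetramethoxy-[3,3′-bichromane]-2,2′-dione | O=C1Oc2cc(O)cc(O)c2[C@@H](c2ccc(O)cc2)[C@H]1[C@H]1C(=O)Oc2c(OC)c(OC)c(OC)c(OC)c2[C@H]1c1ccc(O)cc1
A7 | alternative 3 | (3R,3aR,6R,6aR)-3,6-bis(4-hydroxyphenyl)tetrahydrofuro[3,4-c]furan-1,4-dione | O=C1O[C@@H](c2ccc(O)cc2)[C@@H]2C(=O)O[C@@H](c3ccc(O)cc3)[C@H]12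
A8 | alternative 3 | phloroglucinol (benzene-1,3,5-triol) | Oc1cc(O)cc(O)c1
A9 | alternative 3 | (E)-3-(4-hydroxyphenyl)prop-2-enoic acid (p-coumaric acid) | OC(=O)/C=C/c1ccc(O)cc1
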